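**Plan**

1. Retrosynthesis: the C5–aryl bond of the tetrahydrofuran is cut first (the 4-hydroxy-3,5-dimethoxyphenyl ring leaves as 2,6-dimethoxyphenol and C5 becomes a lactone carbonyl). Both methyls are then traced back to the CH2 arms of a fused thiolane (two C–S bonds), and the C3–CH2 and C4–CH2 bonds are cut together to give a 5-aryl butenolide and a CH2=S(+)–CH2(−) dipole.
2. The butenolide is cut at its C=C bond and its ester C–O bond, and the allylic alcohol at the vinyl–carbinol bond, which leads to veratraldehyde.
3. Forward: vinylation, enzymatic resolution and acryloylation build the chain; metathesis closes the oxygen ring; cycloaddition fuses the sulfur ring on; Raney Ni cuts it open; the lactone is reduced, acetalised and arylated.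
4. Enabling feature: on the tetrahydrofuran ring the methyls at C3 and C4 are cis to each other and both trans to the 3,4-dimethoxyphenyl group at C2. A five-membered ring fused across C3–C4 on the face away from that aryl leaves exactly this pattern once its sulfur is excised.
5. Stereochemistry: C2 comes from the lipase resolution; C3 and C4 from the anti, suprafacial cycloaddition, carried unchanged through desulfurisation; C5 from attack of the phenol on the oxocarbenium ion opposite the two cis methyls.

Key step: step 5

Remark: Candida antarctica lipase B is assumed to show its usual preference for secondary 1-aryl carbinols (aryl as the large group, vinyl as the medium one) and to acylate the (R)-alcohol, so the (S)-alcohol needed for C2 is the unreacted one.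

**Step 1**
Reactants: 1 veratraldehyde; 2 vinylmagnesium bromide
Product: 3 rac-1-(3,4-dimethoxyphenyl)prop-2-en-1-ol
Conditions: CH2=CHMgBr, THF, 0 °C; then sat. aq NH4Cl
Reagents that add atoms: vinylmagnesium bromide 2, C=C[Mg]Br
Why: Grignard 1,2-addition of the vinyl nucleophile to the aldehyde gives the allylic alcohol as a racemate, which is acceptable because the next step resolves it, and the buffered quench avoids acid-promoted allylic transposition.

**Step 2**
Reactants: 3 rac-1-(3,4-dimethoxyphenyl)prop-2-en-1-ol
Product: 4 (S)-1-(3,4-dimethoxyphenyl)prop-2-en-1-ol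
Conditions: Novozym 435 (immobilised Candida antarctica lipase B), vinyl acetate, t-BuOMe, 30 °C, stopped just past half conversion
Reagents that add atoms: none
Why: Lipase-catalysed kinetic resolution by irreversible transesterification should acetylate the (R)-alcohol and leave the (S)-alcohol, which fixes C2 of the target, and running slightly past half conversion should raise the enantiopurity of the recovered alcohol.

**Step 3**
Reactants: 4 (S)-1-(3,4-dimethoxyphenyl)prop-2-en-1-ol; 5 acryloyl chloride
Product: 6 (S)-1-(3,4-dimethoxyphenyl)prop-2-en-1-yl acrylate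
Conditions: Et3N, CH2Cl2, −20 → 0 °C
Reagents that add atoms: acryloyl chloride 5, C=CC(=O)Cl
Why: O-acylation of the secondary alcohol with an acid chloride and an amine base does not touch the C–O stereocentre, and the cold, basic medium should keep the ionisation-prone electron-rich benzylic allylic ester from rearranging.

**Step 4**
Reactants: 6 (S)-1-(3,4-dimethoxyphenyl)prop-2-en-1-yl acrylate
Product: 7 (S)-5-(3,4-dimethoxyphenyl)furan-2(5H)-one
Conditions: second-generation Grubbs catalyst (H2IMes)(PCy3)Cl2Ru=CHPh (5 mol %), CH2Cl2 (0.02 M), 40 °C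
Reagents that add atoms: none
Why: Ring-closing metathesis of the allyl and acrylate alkenes closes the butenolide with loss of ethylene, a standard route to 5-substituted butenolides, and the neutral conditions leave the now acidic C5–H stereocentre alone.

**Step 5**
Reactants: 7 (S)-5-(3,4-dimethoxyphenyl)furan-2(5H)-one; 8 chloromethyl trimethylsilylmethyl sulfide
Product: 10 (3S,3aS,6aR)-3-(3,4-dimethoxyphenyl)tetrahydro-1H-thieno[3,4-c]furan-1(3H)-one, via thioformaldehyde S-methylide 9 (not isolated)
Conditions: CsF (dried), MeCN, 0 °C → rt, slow addition of 8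
Reagents that add atoms: chloromethyl trimethylsilylmethyl sulfide 8, C[Si](C)(C)CSCCl
Why: Fluoride attacks silicon of 8 and chloride leaves in a 1,3-elimination, which gives thioformaldehyde S-methylide 9, a nucleophilic 1,3-dipole that adds in a concerted suprafacial (3+2) cycloaddition across the electron-poor C3=C4 bond of 7 and forms both C–CH2 bonds at once. The closest known reaction type is the 1,3-dipolar cycloaddition of this same parent thiocarbonyl ylide, generated in the same way, to butenolides, maleimides and enoates. The one ring closed is the thiolane, by an intermolecular (3+2) cycloaddition in which the two C–C bonds form together, so it ends up cis-fused to the lactone. The two new stereocentres C3a and C6a (C3 and C4 of the target) are controlled by the stereocentre C5 of the butenolide: the dipole approaches the flat ring on the face opposite the 3,4-dimethoxyphenyl group, and their mutual cis relation follows from the suprafacial addition. The step needs facial selectivity only, since the symmetric dipole raises no regiochemical question, and the aryl group on the sp3 carbon next to the alkene secures it. Slow addition of 8 to barely soluble CsF keeps the contact of the acidic C5–H with fluoride short, and the saturated adduct no longer has that acidity.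

**Step 6**
Reactants: 10 (3S,3aS,6aR)-3-(3,4-dimethoxyphenyl)tetrahydro-1H-thieno[3,4-c]furan-1(3H)-one
Product: 11 (3R,4S,5S)-5-(3,4-dimethoxyphenyl)-3,4-dimethyldihydrofuran-2(3H)-one
Conditions: Raney Ni (W-2, washed to neutrality, aged in acetone), EtOH, 50 °C
Reagents that add atoms: none
Why: Raney nickel desulfurisation replaces both C–S bonds by C–H bonds and so turns the two ring CH2 groups into methyls without breaking any bond at C3 or C4, while neutral, acetone-aged nickel is chosen to spare the benzylic C–O bond and the centre next to the carbonyl.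

**Step 7**
Reactants: 11 (3R,4S,5S)-5-(3,4-dimethoxyphenyl)-3,4-dimethyldihydrofuran-2(3H)-one
Product: 12 (3R,4S,5S)-5-(3,4-dimethoxyphenyl)-3,4-dimethyltetrahydrofuran-2-ol (mixture of anomers)
Conditions: i-Bu2AlH, CH2Cl2, −78 °C; then aq potassium sodium tartrate
Reagents that add atoms: none
Why: Partial reduction of a γ-lactone with i-Bu2AlH stops at the lactol because the tetrahedral aluminium hemiacetal survives at −78 °C until work-up, and the three ring stereocentres are not involved (the new anomeric centre is erased in step 9).

**Step 8**
Reactants: 12 (3R,4S,5S)-5-(3,4-dimethoxyphenyl)-3,4-dimethyltetrahydrofuran-2-ol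
Product: 13 (2S,3S,4R)-2-(3,4-dimethoxyphenyl)-5-methoxy-3,4-dimethyltetrahydrofuran (mixture of anomers)
Conditions: MeOH, pyridinium p-toluenesulfonate (cat.), rt
Reagents that add atoms: methanol, CO
Why: Acid-catalysed acetalisation of the lactol (Fischer-type glycosidation) gives a storable oxocarbenium precursor, and the weak pyridinium acid should leave the benzylic ether and the methyl-bearing centres unchanged.

**Step 9**
Reactants: 13 (2S,3S,4R)-2-(3,4-dimethoxyphenyl)-5-methoxy-3,4-dimethyltetrahydrofuran; 14 2,6-dimethoxyphenol
Product: 16 (2S,3S,4R,5R)-2-(3,4-dimethoxyphenyl)-5-(4-hydroxy-3,5-dimethoxyphenyl)-3,4-dimethyltetrahydrofuran, via cyclic oxocarbenium ion 15 (not isolated)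
Conditions: BF3·OEt2, CH2Cl2, −78 → −20 °C
Reagents that add atoms: 2,6-dimethoxyphenol 14, COc1cccc(OC)c1O
Why: BF3 ionises the acetal to oxocarbenium ion 15, which is trapped in a Friedel–Crafts arylation at the position para to the phenol OH (both ortho positions are blocked), and the arene should approach the face opposite the two cis methyls, so the new aryl ends up trans to the C4 methyl and cis to the C2 aryl, which is also the more stable arrangement should the benzylic ether reopen.

**Compound list**

1 | veratraldehyde (3,4-dimethoxybenzaldehyde) | COc1ccc(C=O)cc1OC | starting material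
2 | vinylmagnesium bromide | C=C[Mg]Br | starting material
3 | rac-1-(3,4-dimethoxyphenyl)prop-2-en-1-ol | COc1ccc(C(O)C=C)cc1OC | intermediate
4 | (S)-1-(3,4-dimethoxyphenyl)prop-2-en-1-ol | COc1ccc([C@@H](O)C=C)cc1OC | intermediate
5 | acryloyl chloride | C=CC(=O)Cl | starting material
6 | (S)-1-(3,4-dimethoxyphenyl)prop-2-en-1-yl acrylate | COc1ccc([C@@H](OC(=O)C=C)C=C)cc1OC | intermediate
7 | (S)-5-(3,4-dimethoxyphenyl)furan-2(5H)-one | COc1ccc([C@H]2OC(=O)C=C2)cc1OC | intermediate
8 | chloromethyl trimethylsilylmethyl sulfide | C[Si](C)(C)CSCCl | starting material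
9 | thioformaldehyde S-methylide (parent thiocarbonyl ylide, not isolated) | C=[S+][CH2-] | intermediate
10 | (3S,3aS,6aR)-3-(3,4-dimethoxyphenyl)tetrahydro-1H-thieno[3,4-c]furan-1(3H)-one (cis-fused, aryl anti to the thiolane) | COc1ccc([C@H]2OC(=O)[C@@H]3CSC[C@H]23)cc1OC | intermediate
11 | (3R,4S,5S)-5-(3,4-dimethoxyphenyl)-3,4-dimethyldihydrofuran-2(3H)-one | COc1ccc([C@H]2OC(=O)[C@H](C)[C@@H]2C)cc1OC | intermediate
12 | (3R,4S,5S)-5-(3,4-dimethoxyphenyl)-3,4-dimethyltetrahydrofuran-2-ol (both anomers) | COc1ccc([C@H]2OC(O)[C@H](C)[C@@H]2C)cc1OC | intermediate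
13 | (2S,3S,4R)-2-(3,4-dimethoxyphenyl)-5-methoxy-3,4-dimethyltetrahydrofuran (both anomers) | COc1ccc([C@H]2OC(OC)[C@H](C)[C@@H]2C)cc1OC | intermediate
14 | 2,6-dimethoxyphenol | COc1cccc(OC)c1O | starting material
15 | (2S,3S,4R)-2-(3,4-dimethoxyphenyl)-3,4-dimethyl-3,4-dihydro-2H-furan-1-ium (cyclic oxocarbenium ion, not isolated) | COc1ccc([C@H]2[O+]=C[C@H](C)[C@@H]2C)cc1OC | intermediate
16 | (2S,3S,4R,5R)-2-(3,4-dimethoxyphenyl)-5-(4-hydroxy-3,5-dimethoxyphenyl)-3,4-dimethyltetrahydrofuran, also named 4-[(2R,3R,4S,5S)-5-(3,4-dimethoxyphenyl)-3,4-dimethyltetrahydrofuran-2-yl]-2,6-dimethoxyphenol | COc1ccc([C@H]2O[C@@H](c3cc(OC)c(O)c(OC)c3)[C@H](C)[C@@H]2C)cc1OC | target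

**Step count**

Total: 9 steps. Longest linear sequence: 9 steps, from veratraldehyde 1 to 16.

**Steps most likely to fail**

Step 5. Fluoride may remove the C5 proton of 7, which is benzylic and vinylogous to the carbonyl. That would erode the enantiopurity or shift the double bond before the dipole adds. The dipole may also be lost to self-reaction if the butenolide traps it slowly. The fallback introduces the two methyls one at a time. It sets out from 7. Conjugate addition of Me2CuLi (from MeLi and CuI) in Et2O at −78 °C, anti to the aryl, should give (4S,5S)-5-(3,4-dimethoxyphenyl)-4-methyldihydrofuran-2(3H)-one F1. Enolisation with LiN(i-Pr)2 in THF at −78 °C and methylation with MeI, anti to the C4 methyl, should give the all-trans lactone (3S,4S,5S)-5-(3,4-dimethoxyphenyl)-3,4-dimethyldihydrofuran-2(3H)-one F2. A second enolisation followed by kinetic protonation with a bulky proton donor such as 2,6-di-tert-butyl-4-methylphenol, from the face opposite the C4 methyl, should invert C3. The route is rejoined at 11. The cost is that the cis-dimethyl relation then depends on a kinetic protonation.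

Step 9. The arylation may lose control in several ways: attack on the methyl-bearing face of the oxocarbenium ion, O-alkylation or attack at a wrong position of the phenol, proton loss from the oxocarbenium ion to an enol ether (which would scramble the neighbouring methyl-bearing centre), or reopening of the benzylic ether at C2. The fallback makes the C5–aryl bond by carbonyl addition and closes the ring afterwards by C–O bond formation. Commercial 4-bromo-2,6-dimethoxyphenol would be silylated (t-BuMe2SiCl, imidazole, DMF) to (4-bromo-2,6-dimethoxyphenoxy)(tert-butyl)dimethylsilane F3. Treatment with n-BuLi in THF at −78 °C would give [4-(tert-butyldimethylsilyloxy)-3,5-dimethoxyphenyl]lithium F4. The fallback sets out from lactol 12. An excess of F4 added to its open hydroxy aldehyde form should give (1S,2S,3R)-4-[4-(tert-butyldimethylsilyloxy)-3,5-dimethoxyphenyl]-1-(3,4-dimethoxyphenyl)-2,3-dimethylbutane-1,4-diol F5 as both C4 epimers. Acid-mediated cyclodehydration (catalytic p-TsOH, CH2Cl2, 0 °C) runs through a para-oxygenated benzylic cation and is reversible. It should therefore settle at the isomer with each aryl trans to its neighbouring methyl, tert-butyl{4-[(2R,3R,4S,5S)-5-(3,4-dimethoxyphenyl)-3,4-dimethyltetrahydrofuran-2-yl]-2,6-dimethoxyphenoxy}dimethylsilane F6. Bu4NF in THF would then free the phenol, and the route is rejoined at 16.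

Step 6. The nickel may over-reduce by hydrogenolysis of the benzylic C5–O bond of the lactone next to the electron-rich ring, or alkali left in the nickel may epimerise C3 next to the carbonyl. The fallback changes the order so that sulfur is removed after the carbonyl is gone. It sets out from 10. i-Bu2AlH in CH2Cl2 at −78 °C should give (3S,3aS,6aR)-3-(3,4-dimethoxyphenyl)tetrahydro-1H,3H-thieno[3,4-c]furan-1-ol F7. MeOH with catalytic pyridinium p-toluenesulfonate should give its methyl acetal, cis-fused 1-(3,4-dimethoxyphenyl)-3-methoxytetrahydro-1H,3H-thieno[3,4-c]furan with the ring configuration of 10, F8. Raney Ni in EtOH would then be applied to F8, which has no enolisable centre and whose benzylic oxygen is an ether and not an acyloxy group. The route is rejoined at 13.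

**Further compounds**

F1 | step 5 | (4S,5S)-5-(3,4-dimethoxyphenyl)-4-methyldihydrofuran-2(3H)-one | COc1ccc([C@H]2OC(=O)C[C@@H]2C)cc1OC
F2 | step 5 | (3S,4S,5S)-5-(3,4-dimethoxyphenyl)-3,4-dimethyldihydrofuran-2(3H)-one | COc1ccc([C@H]2OC(=O)[C@@H](C)[C@@H]2C)cc1OC
F3 | step 9 | (4-bromo-2,6-dimethoxyphenoxy)(tert-butyl)dimethylsilane | COc1cc(Br)cc(OC)c1O[Si](C)(C)C(C)(C)C
F4 | step 9 | [4-(tert-butyldimethylsilyloxy)-3,5-dimethoxyphenyl]lithium | [Li]c1cc(OC)c(O[Si](C)(C)C(C)(C)C)c(OC)c1
F5 | step 9 | (1S,2S,3R)-4-[4-(tert-butyldimethylsilyloxy)-3,5-dimethoxyphenyl]-1-(3,4-dimethoxyphenyl)-2,3-dimethylbutane-1,4-diol (both C4 epimers) | COc1ccc([C@@H](O)[C@@H](C)[C@@H](C)C(O)c2cc(OC)c(O[Si](C)(C)C(C)(C)C)c(OC)c2)cc1OC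
F6 | step 9 | tert-butyl{4-[(2R,3R,4S,5S)-5-(3,4-dimethoxyphenyl)-3,4-dimethyltetrahydrofuran-2-yl]-2,6-dimethoxyphenoxy}dimethylsilane | COc1ccc([C@H]2O[C@@H](c3cc(OC)c(O[Si](C)(C)C(C)(C)C)c(OC)c3)[C@H](C)[C@@H]2C)cc1OC
F7 | step 6 | (3S,3aS,6aR)-3-(3,4-dimethoxyphenyl)tetrahydro-1H,3H-thieno[3,4-c]furan-1-ol (both anomers) | COc1ccc([C@H]2OC(O)[C@@H]3CSC[C@H]23)cc1OC
F8 | step 6 | cis-fused 1-(3,4-dimethoxyphenyl)-3-methoxytetrahydro-1H,3H-thieno[3,4-c]furan, ring configuration as in 10 (both anomers) | COc1ccc([C@H]2OC(OC)[C@@H]3CSC[C@H]23)cc1OC
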